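The numbers in the tables were computed on assumed constants; scatter was added.

**Holding ratio.** Per molar of D charged, the highest E read stood lower in the hotter run, and I built on that.

| setting | spring | noon | Wednesday's | Saturday's | Monday's |
|---|---|---|---|---|---|
| G | 25 mM | 40 mM | 18 mM | 18 mM | 18 mM |
| D | 1.5 equiv | 1.5 equiv | 1.50 equiv | 1.50 equiv | 1.50 equiv |
| X | 0.36 mM | 0.36 mM | 0.360 mM | 0.360 mM | 0.360 mM |
| temperature | 10 °C | 21 °C |  | 5 °C | 25 °C |
| remark | run made earlier | run made earlier | at 5 °C until 3.0 h, from then on at 25 °C |  |  |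
| time |  |  | 15 h | 15 h | 15 h |

| spring: time / h | spring: E / % | noon: time / h | noon: E / % |
|---|---|---|---|
| 1.33 | 12.8 | 0.667 | 12.2 |
| 4.00 | 15.6 | 1.00 | 11.6 |
| 8.00 | 11.5 | 2.00 | 6.8 |
| 10.0 | 11.2 | 4.00 | 2.9 |
| 15.0 | 8.7 | 6.00 | 3.9 |

(scatter of a reading: 1 percentage point)

- which flask leads in amount of E, in percent of the G charged ("all alike" within 1.5 percentage points) (Wednesday's / Saturday's / Monday's / all alike)
- how much E is there at the end, in percent of the G charged: Wednesday's
- how much E is there at the end, in percent of the G charged: Saturday's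
- how much E is there at the end, in percent of the G charged: Monday's



I defined the holding ratio as the highest E read, as a share of the G charged, over the concentration of D charged: a crude stand-in for an equilibrium constant. The spring run read 4.16 M⁻¹. The noon run read 2.03 M⁻¹ at its earliest reading, which may already lie past the peak. A straight line of the logarithm against temperature gave 5.76 M⁻¹ at 5 °C, the holding ratio I carried on.

**Two ways.** Saturday's flask was charged with 27.0 mM of D, so way one put its E at 15.6 %, with no loss charged.

Way two began from the spring peak and applied the fade, the first-order fall of E after its peak. Spring read 0.0531 h⁻¹ and noon 0.431 h⁻¹, so the same line gave 0.0205 h⁻¹ at 5 °C. Over the whole 15 h that left 11.5 %.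

The ways parted, and each cheated. Way two charged fade for the hours before the peak, while way one charged none. I therefore took way one's level and faded it from 4.00 h, the time of the spring peak, which gave 12.4 %. By that line the fade half-life at 5 °C, 33.8 h, was longer than the run. At 25 °C the line gave 0.751 h, far shorter than the hot hours of Wednesday's flask. I expected little E in that flask and in Monday's.

**The forecast.** It named Saturday's as leader, with 12.5 % there, 1.8 % in Wednesday's and 1.5 % in Monday's: “roughly 16% falls to about 12.5% at 15 h”. My own figure stood slightly below its Saturday value.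

**The flasks.** Saturday's led with 14.8 %, against 0.623 % in Wednesday's and 0.505 % in Monday's. The forecast held: the lead over Wednesday's flask was 14 percentage points, far above the margin.

    G + D ⇌ E (K = 12.0 M⁻¹, k = 2.30 M⁻¹ h⁻¹, Ea = 75.0 kJ mol⁻¹, ΔH = −51.0 kJ mol⁻¹)
    G + D ⇌ Z (K = 1700 M⁻¹, k = 1.00 M⁻¹ h⁻¹, Ea = 77.0 kJ mol⁻¹, ΔH = −28.0 kJ mol⁻¹)
    D + X → J (k = 42.0 M⁻¹ h⁻¹, Ea = 66.0 kJ mol⁻¹)
    2 D → L (k = 0.150 M⁻¹ h⁻¹, Ea = 72.0 kJ mol⁻¹)
    (constants at 5 °C)

In Saturday's flask, half the turnover of the step to E up to the asked time was done by 1.56 h, whereas half of G took 35.1 h to convert. At 15.0 h that flask's E stood beside 62.1 % of unbound G. At 7.50 h, Saturday's E over D charged gave 5.84 M⁻¹, beside the carried 5.76 M⁻¹.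

**Second flask.** The neighbour of Saturday's flask, charged with 0.900 equiv of D, started from 16.2 mM of D, so the holding ratio gives 9.33 %, with no loss charged. The computed neighbour gives 10.2 % at its end.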